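(The earlier runs and the new flask are simulated with constants of no real substance; the scatter is artificial.)

Target is what noon and dusk are asked for, and the blue and teal runs, made at other temperatures, are what can be read.

| flask | substrate | catalyst | temperature | remark | time |
|---|---|---|---|---|---|
| blue | 0.10 M | 2 mM | 88 °C | run made earlier |  |
| teal | 0.40 M | 2 mM | 104 °C | run made earlier |  |
| noon | 0.20 M | 2.0 mM | 80 °C |  | 12 h |
| dusk | 0.20 M | 2.0 mM | 110 °C |  | 12 h |

| run | time / h | target / % |
|---|---|---|
| blue | 1.00 | 8.5 |
| blue | 1.50 | 12.6 |
| blue | 2.50 | 19.7 |
| blue | 4.00 | 26.8 |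
| blue | 8.00 | 38.8 |
| blue | 12.0 | 43.6 |
| teal | 0.250 | 8.2 |
| teal | 0.833 | 20.2 |
| teal | 1.33 | 27.8 |
| teal | 2.00 | 34.3 |
| teal | 3.00 | 39.4 |
| teal | 4.00 | 42.3 |

(each reading ± 0.5 percentage points)

1. the flask with the highest amount of target, in percent of the substrate charged ("all alike" if they lie within 1.5 percentage points) (noon / dusk / all alike)
2. final target, as a percentage of the substrate charged, in noon
3. final target, as a percentage of the substrate charged, in dusk

- in a conversion other conformer counts as not yet reacted

The flask is built up here one process at a time. First comes the main step by itself: substrate meets catalyst and becomes target. With catalyst held at one level this is pseudo-first-order, so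

target share = 1 − e^(−s·t).

The first reading of each run gives s: 0.0888 /h in blue and 0.342 /h in teal. Temperature and substrate changed together between these runs, so this reckoning assumes that the amount of substrate does not alter s. The activation energy is then 95.5 kJ/mol, which puts noon at 40.5% and dusk at 99.9%.

But both runs bend towards a ceiling: their last readings extrapolate to 46.8% in blue and 46.1% in teal. So this reckoning adds a second step, the turning of substrate into other conformer, as a sharer of the substrate. With the mean ceiling Y = 46.5%, assumed the same at each temperature,

target share = Y·(1 − e^(−n)),  n = k·t.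

Mid-curve readings give k = 0.221 /h in blue and 0.685 /h in teal, hence 80.2 kJ/mol. Noon thus reaches n = 1.45, its clock reading, the number of time constants run by the end. Dusk reaches 12.3. In this reckoning the second step takes noon to 35.5% and dusk to 46.5%.

A further step may show as a tail: teal's last readings, loose under a scatter of 0.5 percentage points, run at 0.565 /h, slower than its mid-curve pace. Even that pace gives 6.78 time constants in 12 h at teal's cooler 104 °C, so this reckoning leaves dusk at its ceiling and ahead of noon.

The forecast, from “a reversible first-order approach to equilibrium”, gave 35% for noon and 44% for dusk, each lower than this reckoning, and named dusk.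

After 12 h, noon holds 34.1% of target and dusk 48.4%, so dusk holds most.

    catalyst + other conformer → catalyst + isomer of the product A (k = 0.00434 /M/s, Ea = 66.0 kJ/mol)
    substrate ⇌ other conformer (K = 16.7, k = 1.21 × 10⁻⁵ /s, Ea = 109 kJ/mol, ΔH = −24.0 kJ/mol)
    target ⇌ isomer of the product B (K = 0.135, k = 2.51 × 10⁻⁵ /s, Ea = 105 kJ/mol, ΔH = −59.0 kJ/mol)
    substrate + catalyst → catalyst + target (k = 0.00751 /M/s, Ea = 87.0 kJ/mol)
    (constants at 80 °C)

Dusk's figure moves by 5 points when its catalyst falls to 1.55 mM. Noon's clock reading of 1.45 allows 76.5% of the reckoned ceiling, and noon stands at 73.3% of it. For a repeat of noon at 55 °C, the same pace rule gives a clock reading of 0.181, which means 7.70% of target, and that flask held 6.24% of target with 90.6% of substrate.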